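## Retrosynthetic overview

1. The C2-symmetric target 17 is opened at both ring C3=C4 bonds: a two-fold ring-closing metathesis of the acyclic bis-epoxy hexaene diol 15 closes both cyclohexenes last, in one operation.
2. 15 comes from a two-directional double allylboration of tetraene dialdehyde 12 with the (R)-epoxygeranyl boronate 4; this sets all four carbinol and quaternary centres.
3. 12 comes from oxidative homocoupling of dienylstannane aldehyde 11, made from 4-bromopent-4-enal 9 (acetaldehyde hydrazone + 2,3-dibromopropene) and a distannylethene.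
4. 4 comes from geranyl acetate by Shi epoxidation (sets the epoxide centre) and allylic borylation.
5. Ring order: the epoxide of each reagent molecule first (step 1), then both cyclohexenes simultaneously (step 7).

Assumption: the D-fructose-derived Shi ketone gives the (R)-epoxide on a Me2C=CH–CH2R alkene and (S)-TRIP directs allyl transfer to the aldehyde Si face (the senses known for simple substrates); if either sense were reversed the antipodal catalyst would be used.

## Route

Step 1
Reactants: 1 geranyl acetate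
Product: 2 (R)-6,7-epoxygeranyl acetate, (2E)-5-[(2R)-3,3-dimethyloxiran-2-yl]-3-methylpent-2-en-1-yl acetate
Conditions: 1,2:4,5-di-O-isopropylidene-β-D-erythro-2,3-hexodiulo-2,6-pyranose (D-fructose-derived Shi ketone, 30 mol %), Oxone (2KHSO5·KHSO4·K2SO4), K2CO3, Bu4NHSO4, MeCN/dimethoxymethane–aq. Na2B4O7/Na2EDTA (pH 10.5), 0 °C
Reagents that add atoms: potassium peroxymonosulfate (the oxidant in Oxone), [K+].[O-]S(=O)(=O)OO
Why: Shi asymmetric epoxidation, in which the chiral dioxirane attacks only the electron-rich 6,7-alkene (the 2,3-alkene is deactivated by the allylic acetate) through a spiro transition state that sets the (R) epoxide centre.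

Step 2
Reactants: 2 (R)-6,7-epoxygeranyl acetate; 3 bis(pinacolato)diboron
Product: 4 (R)-epoxygeranyl pinacolboronate, 2-{(2E)-5-[(2R)-3,3-dimethyloxiran-2-yl]-3-methylpent-2-en-1-yl}-4,4,5,5-tetramethyl-1,3,2-dioxaborolane
Conditions: Pd2(dba)3 (2.5 mol %), DMSO, 50 °C
Reagents that add atoms: none
Why: Miyaura-type borylation of an allylic acetate through a π-allylpalladium intermediate puts boron on the unhindered primary terminus with the E geometry kept, while the non-allylic epoxide is inert to zerovalent palladium and no stereocentre is touched.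

Step 3
Reactants: 5 acetaldehyde N,N-dimethylhydrazone; 6 2,3-dibromopropene
Product: 9 4-bromopent-4-enal, via lithio hydrazone 7 (not isolated), via bromoalkenyl hydrazone 8 (not isolated)
Conditions: LiN(iPr)2, THF, 0 °C; then 6, −78 °C to rt; then 2 M aq. HCl, pentane, rt
Reagents that add atoms: water, O
Why: Corey–Enders-type hydrazone aza-enolate alkylation, in which the lithio species displaces only the allylic bromide of 6 (SN2, vinyl bromide inert) and acid hydrolysis of the C=N bond frees the aldehyde; no stereocentre is formed.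

Step 4
Reactants: 9 4-bromopent-4-enal; 10 (E)-1,2-bis(tributylstannyl)ethene (3 equiv)
Product: 11 (5E)-4-methylidene-6-(tributylstannyl)hex-5-enal
Conditions: Pd(PPh3)4 (5 mol %), CuI (10 mol %), DMF, 50 °C
Reagents that add atoms: none
Why: Stille cross-coupling of the alkenyl bromide with one tin terminus of the excess distannane goes with retention to the (E)-dienylstannane under neutral conditions that spare the enolisable aldehyde.

Step 5
Reactants: 11 (5E)-4-methylidene-6-(tributylstannyl)hex-5-enal (2 equiv)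
Product: 12 (5E,7E)-4,9-dimethylidenedodeca-5,7-dienedial
Conditions: Cu(NO3)2·3H2O (1.1 equiv per tin), THF, rt, dark
Reagents that add atoms: none
Why: Copper-mediated oxidative homocoupling of an alkenylstannane (tin-to-copper transmetalation, then C–C coupling with retention at both alkenes) joins two halves into the E,E-tetraene.

Step 6
Reactants: 12 (5E,7E)-4,9-dimethylidenedodeca-5,7-dienedial; 4 (R)-epoxygeranyl pinacolboronate (2.4 equiv)
Product: 15 (3S,4R,8E,10E,15R,16S)-3,16-bis{2-[(2R)-3,3-dimethyloxiran-2-yl]ethyl}-3,16-dimethyl-7,12-dimethylideneoctadeca-1,8,10,17-tetraene-4,15-diol, via mono-adduct borate 13 (not isolated), via bis-borate 14 (not isolated)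
Conditions: (S)-3,3'-bis(2,4,6-triisopropylphenyl)-1,1'-binaphthyl-2,2'-diyl hydrogen phosphate [(S)-TRIP, 10 mol %], 4 Å MS, toluene, −30 °C; then aq. NaHCO3
Reagents that add atoms: none
Why: Two-fold chiral phosphoric acid-catalysed allylboration (Antilla-type) through closed chair transition states, in which the (S)-acid sends the γ-carbon to the Si face of each aldehyde (4R, 15R), the E geometry of 4 places the chain anti and the methyl syn to the new hydroxyl (3S, 16S), and the double addition diverts minor-enantiomer events into a separable meso-type diastereomer.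

Step 7
Reactants: 15 bis-epoxy hexaene diol
Product: 17 (1R,2S)-2-{2-[(2R)-3,3-dimethyloxiran-2-yl]ethyl}-4-[(1E,3E)-4-[(3S,4R)-3-{2-[(2R)-3,3-dimethyloxiran-2-yl]ethyl}-4-hydroxy-3-methylcyclohex-1-en-1-yl]buta-1,3-dien-1-yl]-2-methylcyclohex-3-en-1-ol, via monocyclic pentaene 16 (not isolated)
Conditions: second-generation Hoveyda–Grubbs catalyst RuCl2(H2IMes)(=CH-C6H4-2-OiPr) (2 × 5 mol %), 1,4-benzoquinone (10 mol %), CH2Cl2 (2 mM), 40 °C, argon sparge
Reagents that add atoms: none
Why: Two-fold ring-closing metathesis, in which each ruthenium alkylidene formed at a vinyl group closes onto the nearby 1,1-disubstituted terminus of the tetraene (six-membered ring favoured over attack on the internal E,E-diene), expels ethene and forms both trisubstituted cyclohexenes without touching the stereocentres, epoxides or free hydroxyls.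

## Compound list

1 | geranyl acetate, (2E)-3,7-dimethylocta-2,6-dien-1-yl acetate | CC(=O)OC/C=C(\C)CCC=C(C)C | starting material
2 | (2E)-5-[(2R)-3,3-dimethyloxiran-2-yl]-3-methylpent-2-en-1-yl acetate | CC(=O)OC/C=C(\C)CC[C@H]1OC1(C)C | intermediate
3 | bis(pinacolato)diboron | CC1(C)OB(OC1(C)C)B1OC(C)(C)C(C)(C)O1 | starting material
4 | 2-{(2E)-5-[(2R)-3,3-dimethyloxiran-2-yl]-3-methylpent-2-en-1-yl}-4,4,5,5-tetramethyl-1,3,2-dioxaborolane | CC1(C)OB(C/C=C(\C)CC[C@H]2OC2(C)C)OC1(C)C | intermediate
5 | acetaldehyde N,N-dimethylhydrazone | CC=NN(C)C | starting material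
6 | 2,3-dibromopropene | C=C(Br)CBr | starting material
7 | lithiated acetaldehyde N,N-dimethylhydrazone (lithium aza-enolate) | [Li+].[CH2-]C=NN(C)C | intermediate
8 | 4-bromopent-4-enal N,N-dimethylhydrazone | C=C(Br)CCC=NN(C)C | intermediate
9 | 4-bromopent-4-enal | C=C(Br)CCC=O | intermediate
10 | (E)-1,2-bis(tributylstannyl)ethene | CCCC[Sn](CCCC)(CCCC)/C=C/[Sn](CCCC)(CCCC)CCCC | starting material
11 | (5E)-4-methylidene-6-(tributylstannyl)hex-5-enal | O=CCCC(=C)/C=C/[Sn](CCCC)(CCCC)CCCC | intermediate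
12 | (5E,7E)-4,9-dimethylidenedodeca-5,7-dienedial | O=CCCC(=C)/C=C/C=C/C(=C)CCC=O | intermediate
13 | mono-adduct: O-pinacolboryl ether of the (R)-carbinol/(S)-quaternary adduct at one aldehyde of 12, other aldehyde free | O=CCCC(=C)/C=C/C=C/C(=C)CC[C@@H](OB1OC(C)(C)C(C)(C)O1)[C@](C)(C=C)CC[C@H]1OC1(C)C | intermediate
14 | bis(O-pinacolboryl) ether of 15 | CC1(C)O[C@@H]1CC[C@@](C)(C=C)[C@H](OB1OC(C)(C)C(C)(C)O1)CCC(=C)/C=C/C=C/C(=C)CC[C@@H](OB1OC(C)(C)C(C)(C)O1)[C@](C)(C=C)CC[C@H]1OC1(C)C | intermediate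
15 | (3S,4R,8E,10E,15R,16S)-3,16-bis{2-[(2R)-3,3-dimethyloxiran-2-yl]ethyl}-3,16-dimethyl-7,12-dimethylideneoctadeca-1,8,10,17-tetraene-4,15-diol | CC1(C)O[C@@H]1CC[C@@](C)(C=C)[C@H](O)CCC(=C)/C=C/C=C/C(=C)CC[C@@H](O)[C@](C)(C=C)CC[C@H]1OC1(C)C | intermediate
16 | mono-cyclised intermediate: one (1R,2S)-cyclohexenol ring closed, the other half still the acyclic (R)-carbinol/(S)-quaternary vinyl/methylidene unit | CC1(C)O[C@@H]1CC[C@@]1(C)C=C(/C=C/C=C/C(=C)CC[C@@H](O)[C@](C)(C=C)CC[C@H]2OC2(C)C)CC[C@H]1O | intermediate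
17 | CNP0229121.4, (1R,2S)-2-{2-[(2R)-3,3-dimethyloxiran-2-yl]ethyl}-4-[(1E,3E)-4-[(3S,4R)-3-{2-[(2R)-3,3-dimethyloxiran-2-yl]ethyl}-4-hydroxy-3-methylcyclohex-1-en-1-yl]buta-1,3-dien-1-yl]-2-methylcyclohex-3-en-1-ol | CC1(C)O[C@@H]1CC[C@@]1(C)C=C(/C=C/C=C/C2=C[C@](C)(CC[C@H]3OC3(C)C)[C@H](O)CC2)CC[C@H]1O | target

## Step count and risks

Total steps: 7. Longest linear sequence: 5 (steps 3, 4, 5, 6, 7); the reagent branch (steps 1, 2) joins at step 6.

**Step 7 (two-fold ring closure on a conjugated tetraene).** The carbene may attack the internal diene or cross-link. The fallback closes one ring per molecule before any polyene exists; it sets out from 4 and comes back at 17. (S)-TRIP-catalysed allylboration of commercial pent-4-ynal (C#CCCC=O) with 4 gives the enynol (5R,6S)-6-{2-[(2R)-3,3-dimethyloxiran-2-yl]ethyl}-6-methyloct-7-en-1-yn-5-ol F1. Ring-closing enyne metathesis (second-generation Grubbs catalyst RuCl2(H2IMes)(PCy3)(=CHPh), ethene atmosphere, CH2Cl2) gives the vinylcyclohexenol (1R,2S)-2-{2-[(2R)-3,3-dimethyloxiran-2-yl]ethyl}-4-ethenyl-2-methylcyclohex-3-en-1-ol F2. Cross-metathesis of its terminal vinyl with vinylboronic acid pinacol ester gives the (E)-dienylboronate F3. Pd(OAc)2-catalysed oxidative homocoupling under O2 (aq. K2CO3, THF) joins two molecules of F3 to give 17.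

**Step 6 (acid catalyst with an epoxide-bearing, γ,γ-disubstituted boronate on a sensitive tetraene dialdehyde).** The fallback keeps the epoxide away from the acid and the tetraene away from the allylation; it sets out from 9 and comes back at 15. Geranyl chloride (CC(C)=CCC/C(C)=C/CCl) and 3 with Pd2(dba)3 in THF give geranyl pinacolboronate F4. (S)-TRIP-catalysed allylboration of 9 with F4 gives the bromo dienol (5R,6S)-2-bromo-6-ethenyl-6,10-dimethylundeca-1,9-dien-5-ol F5. Shi epoxidation as in step 1 (only the trisubstituted alkene reacts) gives the epoxy bromide (3S,4R)-7-bromo-1-[(2R)-3,3-dimethyloxiran-2-yl]-3-ethenyl-3-methyloct-7-en-4-ol F6. Stille coupling with 10 at room temperature (Pd(PPh3)4, CuI, CsF, DMF; fast transmetalation to outrun Heck cyclisation onto the vinyl group) gives the dienylstannane F7. Cu(NO3)2·3H2O homocoupling of F7 as in step 5 gives 15.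

**Step 5 (oxidative homocoupling of a protodestannylation-prone dienylstannane).** The fallback replaces it by a halide/stannane cross-coupling; it sets out from 11 and comes back at 12. Half of 11 is treated with I2 (CH2Cl2, 0 °C) to give the dienyl iodide (5E)-6-iodo-4-methylidenehex-5-enal F8. Stille coupling of F8 with the other half of 11 (PdCl2(MeCN)2, DMF, rt) gives 12 with both alkene geometries retained.

## Further compounds

F1 | step 7 | (5R,6S)-6-{2-[(2R)-3,3-dimethyloxiran-2-yl]ethyl}-6-methyloct-7-en-1-yn-5-ol | C#CCC[C@@H](O)[C@](C)(C=C)CC[C@H]1OC1(C)C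
F2 | step 7 | (1R,2S)-2-{2-[(2R)-3,3-dimethyloxiran-2-yl]ethyl}-4-ethenyl-2-methylcyclohex-3-en-1-ol | C=CC1=C[C@](C)(CC[C@H]2OC2(C)C)[C@H](O)CC1
F3 | step 7 | 2-[(E)-2-{(3S,4R)-3-{2-[(2R)-3,3-dimethyloxiran-2-yl]ethyl}-4-hydroxy-3-methylcyclohex-1-en-1-yl}ethenyl]-4,4,5,5-tetramethyl-1,3,2-dioxaborolane | CC1(C)OB(/C=C/C2=C[C@](C)(CC[C@H]3OC3(C)C)[C@H](O)CC2)OC1(C)C
F4 | step 6 | geranyl pinacolboronate, 2-[(2E)-3,7-dimethylocta-2,6-dien-1-yl]-4,4,5,5-tetramethyl-1,3,2-dioxaborolane | CC(C)=CCC/C(C)=C/CB1OC(C)(C)C(C)(C)O1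
F5 | step 6 | (5R,6S)-2-bromo-6-ethenyl-6,10-dimethylundeca-1,9-dien-5-ol | C=C(Br)CC[C@@H](O)[C@](C)(C=C)CCC=C(C)C
F6 | step 6 | (3S,4R)-7-bromo-1-[(2R)-3,3-dimethyloxiran-2-yl]-3-ethenyl-3-methyloct-7-en-4-ol | C=C(Br)CC[C@@H](O)[C@](C)(C=C)CC[C@H]1OC1(C)C
F7 | step 6 | (1E,6R,7S)-9-[(2R)-3,3-dimethyloxiran-2-yl]-7-ethenyl-7-methyl-3-methylidene-1-(tributylstannyl)non-1-en-6-ol | CCCC[Sn](CCCC)(CCCC)/C=C/C(=C)CC[C@@H](O)[C@](C)(C=C)CC[C@H]1OC1(C)C
F8 | step 5 | (5E)-6-iodo-4-methylidenehex-5-enal | O=CCCC(=C)/C=C/I
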